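Maple, with 16 mM of reagent on 20 mM of substrate, ended its readings at 40.0 min with side product at 52.7 % and target at 41.1 %, so we ask first what end state this charge demands.

| setting | maple | birch | epsilon | eta | theta | beta |
|---|---|---|---|---|---|---|
| substrate | 20 mM | 20 mM | 20 mM (fed, over 50 min) | 20 mM | 20 mM | 20 mM |
| reagent | 16 mM | 8 mM | 16.0 mM | 16.0 mM (in portions, 3, over 50 min) | 16.0 mM | 16.0 mM (fed, over 50 min) |
| remark | run made earlier | run made earlier | all else is in the flask from the start; the feed brings no volume worth counting | first portion at the start, last at 50 min | everything together at the start | all else is in the flask from the start; the feed brings no volume worth counting |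
| time |  |  | 1.0 h | 1.0 h | 1.0 h | 1.0 h |

- maple (time / min: side product / %, target / %): 5.00: 11.7, 25.6; 10.0: 25.9, 31.5; 15.0: 39.2, 37.9; 20.0: 43.8, 41.1; 25.0: 49.7, 40.7; 30.0: 49.7, 43.6; 40.0: 52.7, 41.1
- birch (time / min: side product / %, target / %): 0.500: 0, 3.5; 0.667: 0.9, 3.7; 1.00: 0.3, 6.9; 1.50: 2.2, 9.2; 2.50: 2.9, 12.9; 4.00: 6.6, 20.3; 6.00: 14.3, 23.5

(readings scatter by 1 percentage point)

- a species is counted by the substrate in it: one side product counts as two
- the earlier runs were read with a standard deviation of 1 percentage point

- the flask that comes out highest in amount of side product, in percent of the substrate charged; "all alike" if 1.5 percentage points covers them all (epsilon / eta / theta / beta / all alike)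
- amount of side product at the end, in percent of the substrate charged, epsilon
- amount of side product at the end, in percent of the substrate charged, eta
- amount of side product at the end, in percent of the substrate charged, theta
- amount of side product at the end, in percent of the substrate charged, beta

Side product lags target, so we take it to be target joined to a second substrate: it holds one reagent for 2 substrates, while we let every other converted substrate take one reagent. The charges here give [reagent]/[substrate] = 0.800. With the substrate gone, this balance puts side product at 40.0 % even when every reagent is spent; we call this the reagent floor.

The next question is what moves a flask away from the floor. Each point of reagent left, counted against the substrate charge, adds 2 points, and each point of substrate left takes 2 away. Maple read 13 points above the floor, which, if its substrate was gone, means 6.3 points of reagent unspent, as a reading with its scatter. Theta has maple's charges, so our own reckoning puts it near 52.7 %. For the staged flasks we commit to the balance and to no number of our own.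

The forecast gave epsilon 47 %, eta 68 %, theta 54 % and beta 65 %, with eta highest: “Starving reagent slows target formation, while target still meets plentiful substrate.”

The simulation puts eta highest, with epsilon 49.6 %, eta 64.8 %, theta 53.5 % and beta 56.0 %; beta lies 9 points below the forecast and holds 14.1 % as isomer of the product after 1.00 h.

    reagent + loose pair → isomer of the product (k = 20000 /M/min)
    reagent + tight pair → target (k = 41000 /M/min)
    substrate + target → side product (k = 5.50 /M/min)
    substrate ⇌ tight pair (K = 0.0300, k = 0.0770 /min)
    tight pair ⇌ loose pair (K = 0.560, k = 22.0 /min)

In eta, the floor plus reagent left minus substrate left, each doubled, gives 64.8 % against 64.8 %. In epsilon's neighbour with 12 mM of substrate, the same expression for the floor comes to −66.7 %, and the same sum gives 37.8 % against 37.8 %. In epsilon at 0.513 h, the forward step from substrate to tight pair used substrate at 2.6 times the rate of the step to side product.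

The earlier runs and the new flask were computed for an exercise, and the scatter is random.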